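**Strategy.** The ring closed last is the 1,2-dihydronaphthalene carbocycle (C1–C2–C3=C4–C4a–C8a). It is cut at C1–C2 and C3–C4 into dimethyl fumarate (C2, C3 and their carboxyls) and an aldehyde in which the catechol ring already carries the finished pyranone on a CH2 group (future C1) ortho to the formyl carbon (future C4). The key step exploits the acidity of C1–H, vinylogous to the pyranone ester (C3′=C4′–C5′=C6′–CO2Me) and ortho-benzylic to the formyl iminium. A chiral secondary amine should give an amino-ortho-quinodimethane whose [4+2] addition to fumarate, amine loss and C2 equilibration close the ring, set C1 and funnel all isomers into trans-(1R,2R) in one operation.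

Key step: step 5

Remark (assumptions and numbering): 1, 5, 9, both antipodes of α,α-diphenylprolinol trimethylsilyl ether and the fallback pyranone F3 are taken as purchasable. Atoms are numbered as in the target: naphthalene C1–C8a, pyranone O1′–C6′ with C3′ bonded to C1.

**Step 1**
Reactants: 1 2-oxo-2H-pyran-6-carboxylic acid
Product: 2 methyl 2-oxo-2H-pyran-6-carboxylate
Conditions: MeOH, conc. H2SO4 (cat.), 60 °C
Reagents that add atoms: methanol, CO
Why: Fischer esterification, which should leave the acid-stable 2-pyranone ring untouched, as in the standard preparation of methyl coumalate from coumalic acid.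

**Step 2**
Reactants: 2 methyl 2-oxo-2H-pyran-6-carboxylate
Product: 4 methyl 3-bromo-2-oxo-2H-pyran-6-carboxylate, via dibromide adduct 3 (not isolated)
Conditions: Br2 (1.05 equiv), CH2Cl2, 0 °C → rt; then Et3N (1.2 equiv), 0 °C
Reagents that add atoms: bromine, BrBr
Why: Bromination–dehydrobromination of a 2-pyranone, in which the electrophile should enter at C3 (activated by the ring oxygen and remote from the C6 ester, as for 2-pyranone and methyl coumalate) and Et3N removes HBr from the adduct to restore the pyranone.

**Step 3**
Reactants: 4 methyl 3-bromo-2-oxo-2H-pyran-6-carboxylate; 5 3,4-dimethoxybenzyl chloride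
Product: 7 methyl 3-(3,4-dimethoxybenzyl)-2-oxo-2H-pyran-6-carboxylate, via benzylzinc chloride 6 (not isolated)
Conditions: 5, Zn dust, LiCl, THF, rt; then 4, Pd(OAc)2 (2 mol %), SPhos (4 mol %), THF, rt
Reagents that add atoms: none
Why: LiCl-promoted zinc insertion followed by Negishi cross-coupling, in which oxidative addition into the electron-poor C3–Br bond is fast and the benzylzinc reagent is too mild to attack the lactone or the ester.

**Step 4**
Reactants: 7 methyl 3-(3,4-dimethoxybenzyl)-2-oxo-2H-pyran-6-carboxylate
Product: 8 methyl 3-(2-formyl-4,5-dimethoxybenzyl)-2-oxo-2H-pyran-6-carboxylate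
Conditions: Cl2CHOMe (1.5 equiv), TiCl4 (2.2 equiv), CH2Cl2, −20 → 0 °C; then ice–water
Reagents that add atoms: dichloromethyl methyl ether, COC(Cl)Cl; water, O
Why: Rieche formylation, an electrophilic aromatic substitution that should occur para to the 3-methoxy group and ortho to the benzylic carbon (the most nucleophilic accessible site of the veratryl ring), while the electron-poor pyranone stays inert.

**Step 5**
Reactants: 8 methyl 3-(2-formyl-4,5-dimethoxybenzyl)-2-oxo-2H-pyran-6-carboxylate; 9 dimethyl fumarate
Product: 13 dimethyl (1R,2R)-1-[6-(methoxycarbonyl)-2-oxo-2H-pyran-3-yl]-6,7-dimethoxy-1,2-dihydronaphthalene-2,3-dicarboxylate, via amino-o-quinodimethane 10 (not isolated), via aminotetralin cycloadduct 11 (not isolated), via cis-C2-epimer 12 (not isolated)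
Conditions: (R)-α,α-diphenylprolinol TMS ether (20 mol %), PhCO2H (20 mol %), 9 (1.5 equiv), toluene, 60 °C; then DBU (0.4 equiv), 0 °C → rt
Reagents that add atoms: none
Why: Proposed new method: the amine condenses with the formyl group of 8, and the iminium makes the C1–H2 protons (already vinylogous to the pyranone ester through C3′=C4′–C5′=C6′) acidic enough for benzoate to form the push–pull amino-ortho-quinodimethane 10, which should add fumarate across C1 and C4 with rearomatisation of the catechol ring to give 11; E1cB loss of the amine from C4 then creates C3=C4 and returns the catalyst. The closest known reactions are the secondary-amine-catalysed Diels–Alder reactions of ortho-quinodimethanes generated from 2-alkyl heteroaryl carbaldehydes and nitro-activated 2-methylbenzaldehydes, the amine-catalysed Michael/aldol-condensation route from 2-(nitromethyl)benzaldehydes to 1,2-dihydronaphthalenes, and the photoenol Diels–Alder reaction of 2-benzylbenzaldehydes with fumarates. The carbocycle is closed by an intermolecular (4+2) annulation forming C1–C2 and C3–C4 (if stepwise, Michael addition at C1 followed by 6-(enolexo)-exo-trig Mannich closure). C1 is set by the catalyst: in the reactive E,E-dienamine (amine and pyranone both outside) the CPh2(OTMS) group shields one face at C4, and because the diene is attacked suprafacially the standard shielding model predicts that the (R)-amine gives (1R); the (S)-amine would be used if the sense proved opposite. C2, the most acidic centre of the product (ester α-carbon, allylic to C3=C4), is then equilibrated by the benzoate-buffered DBU to the more stable trans pseudo-diaxial arrangement, so both endo and exo adducts converge on (1R,2R). The step needs intermolecular trapping to outrun 6π-electrocyclisation of 10 onto pyranone C4′ and bonding through C1 rather than C4′ or C6′; the outside position of the pyranone in the reactive E-isomer, the excess of fumarate and the aromaticity regained on bonding at C1 should secure this.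

**Step 6**
Reactants: 13 dimethyl (1R,2R)-1-[6-(methoxycarbonyl)-2-oxo-2H-pyran-3-yl]-6,7-dimethoxy-1,2-dihydronaphthalene-2,3-dicarboxylate
Product: 14 (1R,2R)-1-(6-carboxy-2-oxo-2H-pyran-3-yl)-6,7-dihydroxy-1,2-dihydronaphthalene-2,3-dicarboxylic acid
Conditions: BBr3 (12 equiv), CH2Cl2, −78 °C → rt, Ar; then H2O, 0 °C
Reagents that add atoms: none
Why: BBr3 dealkylation of aryl methyl ethers and methyl esters (bromide attack at the methyl groups) should unveil the catechol and the three acids in one operation without breaking a bond to C1 or C2, the pyranone lactone being stable to acid.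

**Compound list**

1 | 2-oxo-2H-pyran-6-carboxylic acid | O=C(O)c1cccc(=O)o1 | starting material
2 | methyl 2-oxo-2H-pyran-6-carboxylate | COC(=O)c1cccc(=O)o1 | intermediate
3 | methyl trans-3,4-dibromo-2-oxo-3,4-dihydro-2H-pyran-6-carboxylate (racemic, presumed adduct) | COC(=O)C1=C[C@@H](Br)[C@H](Br)C(=O)O1 | intermediate
4 | methyl 3-bromo-2-oxo-2H-pyran-6-carboxylate | COC(=O)c1ccc(Br)c(=O)o1 | intermediate
5 | 3,4-dimethoxybenzyl chloride | COc1ccc(CCl)cc1OC | starting material
6 | (3,4-dimethoxybenzyl)zinc chloride | COc1ccc(C[Zn]Cl)cc1OC | intermediate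
7 | methyl 3-(3,4-dimethoxybenzyl)-2-oxo-2H-pyran-6-carboxylate | COC(=O)c1ccc(Cc2ccc(OC)c(OC)c2)c(=O)o1 | intermediate
8 | methyl 3-(2-formyl-4,5-dimethoxybenzyl)-2-oxo-2H-pyran-6-carboxylate | COC(=O)c1ccc(Cc2cc(OC)c(OC)cc2C=O)c(=O)o1 | intermediate
9 | dimethyl fumarate | COC(=O)/C=C/C(=O)OC | starting material
10 | amino-ortho-quinodimethane: E,E-dienamine of 8 with the (R)-amine, ring dearomatised, exocyclic C4=C4a (N outside) and C1=C8a (pyranone outside) | COC(=O)c1ccc(/C=C2\C=C(OC)C(OC)=C/C2=C\N2CCC[C@@H]2C(O[Si](C)(C)C)(c2ccccc2)c2ccccc2)c(=O)o1 | intermediate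
11 | aminotetralin cycloadduct: (1R)-configured, amine at C4 cis to the pyranone at C1, C2/C3 esters trans to each other (endo/exo mixture, not specified) | COC(=O)C1[C@H](N2CCC[C@@H]2C(O[Si](C)(C)C)(c2ccccc2)c2ccccc2)c2cc(OC)c(OC)cc2[C@H](c2ccc(C(=O)OC)oc2=O)C1C(=O)OC | intermediate
12 | dimethyl (1R,2S)-1-[6-(methoxycarbonyl)-2-oxo-2H-pyran-3-yl]-6,7-dimethoxy-1,2-dihydronaphthalene-2,3-dicarboxylate (cis C2-epimer) | COC(=O)C1=Cc2cc(OC)c(OC)cc2[C@H](c2ccc(C(=O)OC)oc2=O)[C@@H]1C(=O)OC | intermediate
13 | dimethyl (1R,2R)-1-[6-(methoxycarbonyl)-2-oxo-2H-pyran-3-yl]-6,7-dimethoxy-1,2-dihydronaphthalene-2,3-dicarboxylate (trans) | COC(=O)C1=Cc2cc(OC)c(OC)cc2[C@H](c2ccc(C(=O)OC)oc2=O)[C@H]1C(=O)OC | intermediate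
14 | (1R,2R)-1-(6-carboxy-2-oxo-2H-pyran-3-yl)-6,7-dihydroxy-1,2-dihydronaphthalene-2,3-dicarboxylic acid | O=C(O)C1=Cc2cc(O)c(O)cc2[C@H](c2ccc(C(=O)O)oc2=O)[C@H]1C(=O)O | target

**Step count.** Total: 6 steps. Longest linear sequence: 6 steps (1 → 2 → 4 → 7 → 8 → 13 → 14).

**Steps most likely to fail**

1. Step 5 (Proposed new method). The iminium of the electron-rich aldehyde may not be deprotonated at C1, so that no dearomatised diene forms. The diene may also be consumed by electrocyclisation onto pyranone C4′ before fumarate traps it, or the facial selectivity may be poor. The fallback uses known chemistry, sets out from 8 and comes back at 13. Irradiation of 8 at 365 nm with dimethyl fumarate 9 in degassed toluene is a photoenolisation/Diels–Alder reaction of a 2-benzylbenzaldehyde, in which only the E-dienol is trapped. It should give the racemic dimethyl 4-hydroxy-1-[6-(methoxycarbonyl)-2-oxo-2H-pyran-3-yl]-6,7-dimethoxy-1,2,3,4-tetrahydronaphthalene-2,3-dicarboxylate F1, with 1,2-trans expected from endo addition of the ester next to the dienol OH. TsOH (cat.) in toluene at 60 °C should dehydrate F1 across C3–C4 to racemic 13. Preparative chromatography on a chiral stationary phase then removes the (1S,2S)-enantiomer F2 and leaves 13.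

2. Step 2. Bromine may enter at C5 or add across C5=C6, or the adduct may not eliminate cleanly, so that a regioisomeric bromide is carried forward. The fallback fixes the position of substitution through the starting material; it sets out from the zinc reagent 6 and comes back at 7. Fischer esterification of 3-hydroxy-2-oxo-2H-pyran-6-carboxylic acid F3 gives methyl 3-hydroxy-2-oxo-2H-pyran-6-carboxylate F4. Tf2O and pyridine in CH2Cl2 (−78 → 0 °C) convert F4 into the enol triflate methyl 2-oxo-3-(trifluoromethylsulfonyloxy)-2H-pyran-6-carboxylate F5. Negishi coupling of F5 with 6 (Pd(OAc)2, SPhos, THF) then gives 7.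

3. Step 6. Cleavage of the three esters may be incomplete, the lactone may open without reclosing, or long exposure to excess Lewis acid may cause migration of the C3=C4 bond or aromatisation. The fallback separates ester and ether cleavage; it sets out from 13 and comes back at 14. Hydrolysis with 6 M HCl in 1,4-dioxane at 90 °C (acyl–oxygen cleavage, conditions under which the pyranone is stable and trans is the stable C2 configuration) should give (1R,2R)-1-(6-carboxy-2-oxo-2H-pyran-3-yl)-6,7-dimethoxy-1,2-dihydronaphthalene-2,3-dicarboxylic acid F6. A short treatment with BBr3 (4 equiv, −78 → 0 °C) then only has to cleave the two aryl methyl ethers to give 14.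

**Further compounds**

F1 | step 5 | rac-dimethyl (1R,2R)-4-hydroxy-1-[6-(methoxycarbonyl)-2-oxo-2H-pyran-3-yl]-6,7-dimethoxy-1,2,3,4-tetrahydronaphthalene-2,3-dicarboxylate (C3/C4 as formed) | COC(=O)C1C(O)c2cc(OC)c(OC)cc2[C@H](c2ccc(C(=O)OC)oc2=O)[C@H]1C(=O)OC
F2 | step 5 | dimethyl (1S,2S)-1-[6-(methoxycarbonyl)-2-oxo-2H-pyran-3-yl]-6,7-dimethoxy-1,2-dihydronaphthalene-2,3-dicarboxylate | COC(=O)C1=Cc2cc(OC)c(OC)cc2[C@@H](c2ccc(C(=O)OC)oc2=O)[C@@H]1C(=O)OC
F3 | step 2 | 3-hydroxy-2-oxo-2H-pyran-6-carboxylic acid | O=C(O)c1ccc(O)c(=O)o1
F4 | step 2 | methyl 3-hydroxy-2-oxo-2H-pyran-6-carboxylate | COC(=O)c1ccc(O)c(=O)o1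
F5 | step 2 | methyl 2-oxo-3-(trifluoromethylsulfonyloxy)-2H-pyran-6-carboxylate | COC(=O)c1ccc(OS(=O)(=O)C(F)(F)F)c(=O)o1
F6 | step 6 | (1R,2R)-1-(6-carboxy-2-oxo-2H-pyran-3-yl)-6,7-dimethoxy-1,2-dihydronaphthalene-2,3-dicarboxylic acid | O=C(O)C1=Cc2cc(OC)c(OC)cc2[C@H](c2ccc(C(=O)O)oc2=O)[C@H]1C(=O)O
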